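Answer two questions about a series of flasks that differ in the X charged.

    Z ⇌ X, rate k1*([Z] - [X]/K1) per volume of the first phase (K1 = 1.9, k1 = 4.0 s⁻¹)
    Q + Z → Q.Z (k2 = 76 M⁻¹ s⁻¹)
    Z + Q.Z → Z.Q.Z (k3 = 37 M⁻¹ s⁻¹)
    2 Q → Q2 (k4 = 24 M⁻¹ s⁻¹)

| setting | theta | gamma | delta | eta | epsilon |
|---|---|---|---|---|---|
| Q | 1.0 mM | 1.0 mM | 1.0 mM | 1.0 mM | 1.0 mM |
| X | 1.50 mM | 3.00 mM | 6.00 mM | 12.0 mM | 25.0 mM |
| time | 12 s | 12 s | 12 s | 12 s | 12 s |
| volume of the second phase over the first | 1.0 | 1.0 | 1.0 | 1.0 | 1.0 |

- amount of Q.Z at the end, in percent of the Q charged for theta, gamma, delta, eta, epsilon, in this order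
- the shape of the row from first to last (rises all the way / hardly changes / falls all the way / falls, then rises / rises, then falls)

- percent here means Q units held: one Q2 counts as two
- for a step with 2 of a species take k times the square, and two of it per event
- in the second phase: X; everything else is in the first
- charges count per volume of the first phase; a concentration in a rate is the amount of a species over the volume of its own phase; every rate counts per litre of the first phase
- "hardly changes" means that all values lie within two and a half points (for a concentration: within two and a half percent of the largest)
- run time (theta): 12 s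

Begin with the transfer. It relaxes in 0.164 s, far faster than the 12 s run, so take it as at balance. The partition ratio and the volumes then give the free fraction, the part of the X charge that stands as Z before any of it is used: 0.345.

Hold Z at that fraction, which makes the loss of Q pseudo-first-order, and count the turns of a flask: k2 times free Z times the run time. Q.Z is then the middle member of a series whose second step has 0.487 of the rate constant of the first. It peaks at 1.40 turns. My reckoning, as fractions of the Q charge:

| flask | turns | Q.Z at the end |
|---|---|---|
| theta | 0.472 | 0.333 |
| gamma | 0.943 | 0.472 |
| delta | 1.89 | 0.482 |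
| eta | 3.77 | 0.266 |
| epsilon | 7.86 | 0.0417 |

Read down the turns. Gamma stops short of the peak and delta runs past it, so their entries in my column lie close together, and from there the column drops. That makes my shape rises, then falls.

Now distrust the top row. In theta, with Q at its charge and Z at the free fraction, Q goes to Q2 at 0.0480 s⁻¹ and to Q.Z at 0.0393 s⁻¹, so the dimer is the faster loss, a loss the table leaves out. In epsilon the same comparison reads 0.0480 s⁻¹ against 0.655 s⁻¹.

The forecast says 24.5%, 37%, 42.5%, 28% and 5.2%, rises, then falls, on the ground that “Q.Z behaves as the middle member of a consecutive series”. It shares my shape but stands below my column in theta, gamma and delta.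

The simulation gives 24.7%, 37.7%, 43.2%, 27.9% and 5.15%: rises, then falls. Watch delta, which ends at 12.0 s with Q at 14.8% and Z.Q.Z already at 28.3%. The row turns at a reading of 5.4 mM of X. Counted with the free fraction, that charge of X gives 1.69 turns, against 1.40 for the plain series.

The constants used here are invented; the run is a simulation.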